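Ring A (C1–C8–O7–C6–C5; numbering of 3,7-dioxabicyclo[3.3.0]octane, hydroxyl on C1) is closed last, at C6–O7. The key step exploits the free para-hydroxyl of the aryl group on C6, which makes C6 a latent quinone methide carbon as in lignan biosynthesis. Its precursor is an isomer of the target: ring B (C1–C2–O3–C4–C5) carries C1(OH)(C8H2OH) and an exocyclic C5=C6 4-hydroxystyrene. Light-driven tautomerisation gives the para-quinone methide; the C8 hydroxyl adds to C6, closing ring A and setting C5 and C6 without any reagent. The hidden twofold symmetry of the carbon skeleton lets a double Stobbe condensation build both halves; one asymmetric epoxidation with in-situ ring closure sets C1 and C2.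

Key step: step 6

Remark: the atom numbers of the target are kept for the corresponding atoms of all precursors, and aldehyde 2 is taken as commercially available.

Step 1
Reactants: 1 diethyl succinate; 2 4-(allyloxy)-3-methoxybenzaldehyde (2.2 equiv)
Product: 3 (2E,3E)-2,3-bis{[4-(allyloxy)-3-methoxyphenyl]methylidene}butanedioic acid
Conditions: NaOEt (3 equiv), EtOH, reflux; then aq. HCl
Reagents that add atoms: none
Why: Double Stobbe condensation, in which each aldol adduct lactonises onto the neighbouring ester and opens by E1cB elimination to an arylidene carboxylate, should place each aryl group trans to its carboxyl (E,E) and creates no stereocenter.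

Step 2
Reactants: 3
Product: 4 dimethyl (2E,3E)-2,3-bis{[4-(allyloxy)-3-methoxyphenyl]methylidene}butanedioate
Conditions: MeI, K2CO3, DMF, 20 °C
Reagents that add atoms: iodomethane (CI)
Why: O-Alkylation (SN2) of the dicarboxylate should esterify both hindered acids without acid, heat or change of alkene geometry.

Step 3
Reactants: 4
Product: 5 (2E,3E)-2,3-bis{[4-(allyloxy)-3-methoxyphenyl]methylidene}butane-1,4-diol
Conditions: iBu2AlH (5 equiv), CH2Cl2, −78 to 0 °C; aq. KNaC4H4O6
Reagents that add atoms: none
Why: 1,2-Reduction of both conjugated esters by iBu2AlH should give the bis(allylic alcohol) with the alkene geometry unchanged.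

Step 4
Reactants: 5
Product: 7 (2S,3R,4Z)-2-[4-(allyloxy)-3-methoxyphenyl]-4-{[4-(allyloxy)-3-methoxyphenyl]methylidene}-3-(hydroxymethyl)oxolan-3-ol, via (2R,3R)-epoxy diol 6 (not isolated)
Conditions: Ti(OiPr)4 (1.1 equiv), D-(−)-diethyl tartrate (1.3 equiv), tBuOOH (1.2 equiv), 4 Å molecular sieves, CH2Cl2, −25 °C, then 0 °C
Reagents that add atoms: tert-butyl hydroperoxide (CC(C)(C)OO)
Why: Sharpless asymmetric epoxidation of one of the two equivalent allylic alcohols with the D-(−)-tartrate complex should deliver oxygen to the face that makes C1 (R), and the titanium-activated epoxide should then be opened at its electron-rich benzylic carbon C2 by the C4 hydroxyl in the 5-endo mode with inversion, which sets C2 (S), forms ring B and removes the second allylic alcohol from further epoxidation.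

Step 5
Reactants: 7
Product: 8 (2S,3R,4Z)-2-(4-hydroxy-3-methoxyphenyl)-4-[(4-hydroxy-3-methoxyphenyl)methylidene]-3-(hydroxymethyl)oxolan-3-ol
Conditions: Pd(PPh3)4 (5 mol%), morpholine (10 equiv), THF, 20 °C
Reagents that add atoms: none
Why: Tsuji–Trost deallylation, in which zerovalent palladium ionises each aryl allyl ether and morpholine captures the allyl group, should free both phenols under near-neutral conditions that touch neither the styrene, the tertiary allylic alcohol, the benzylic ether nor any stereocenter.

Step 6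
Reactants: 8
Product: 10 (1R,2S,5S,6R)-2,6-bis(4-hydroxy-3-methoxyphenyl)-3,7-dioxabicyclo[3.3.0]octan-1-ol, via para-quinone methide 9 (not isolated)
Conditions: hν (300 nm), CF3CH2OH–MeCN (1:4), degassed, 1 mM, 20 °C
Reagents that add atoms: none
Why: Proposed new method: excitation of the 4-hydroxystyrene of 8 makes C5 strongly basic, the fluoroalcohol protonates it and loss of the phenolic proton gives para-quinone methide 9, whose exocyclic carbon C6 is attacked by the C8 hydroxyl; the closest known reaction types are the photoprotonation of 4-oxygenated styrenes in protic solvents with capture of the benzylic cation or quinone methide by an alcohol, and the biomimetic closure of lignan quinone methides by their own hydroxyl groups. Ring A closes by a 5-exo-trig oxa-1,6-addition, because the C6=C(aryl) bond that is attacked lies outside the new ring. C5 is controlled by strain: only the quinone methide with H on C5 cis to the C1 hydroxyl (C6 cis to C8) can reach the cis-fused bicycle, and the other epimer should rearomatise to 8 and be excited again. C6 is controlled kinetically, the flat quinone methide ring lying on the convex face away from ring B, which puts the aryl group exo and cis to H on C5. The step needs chemoselectivity for C6 over the benzylic ether C2 and freedom from acid, and both are secured because only the aryl group on C6 is conjugated to an alkene and absorbs at 300 nm and because the neutral medium should not ionise C2, C6 or the tertiary C1 alcohol in the ground state, so that no epimerisation is expected.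

Compound list
1 | diethyl succinate | CCOC(=O)CCC(=O)OCC | starting material
2 | 4-(allyloxy)-3-methoxybenzaldehyde | C=CCOc1ccc(C=O)cc1OC | starting material
3 | (2E,3E)-2,3-bis{[4-(allyloxy)-3-methoxyphenyl]methylidene}butanedioic acid | C=CCOc1ccc(/C=C(/C(=O)O)C(=C/c2ccc(OCC=C)c(OC)c2)\C(=O)O)cc1OC | intermediate
4 | dimethyl (2E,3E)-2,3-bis{[4-(allyloxy)-3-methoxyphenyl]methylidene}butanedioate | C=CCOc1ccc(/C=C(/C(=O)OC)C(=C/c2ccc(OCC=C)c(OC)c2)\C(=O)OC)cc1OC | intermediate
5 | (2E,3E)-2,3-bis{[4-(allyloxy)-3-methoxyphenyl]methylidene}butane-1,4-diol | C=CCOc1ccc(/C=C(/CO)C(=C/c2ccc(OCC=C)c(OC)c2)\CO)cc1OC | intermediate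
6 | [(2R,3R)-3-[4-(allyloxy)-3-methoxyphenyl]-2-{(1Z)-1-[4-(allyloxy)-3-methoxyphenyl]-3-hydroxyprop-1-en-2-yl}oxiran-2-yl]methanol | OC[C@]1(O[C@@H]1c1ccc(OCC=C)c(OC)c1)/C(CO)=C\c1ccc(OCC=C)c(OC)c1 | intermediate
7 | (2S,3R,4Z)-2-[4-(allyloxy)-3-methoxyphenyl]-4-{[4-(allyloxy)-3-methoxyphenyl]methylidene}-3-(hydroxymethyl)oxolan-3-ol | OC[C@@]1(O)[C@H](c2ccc(OCC=C)c(OC)c2)OC/C1=C/c1ccc(OCC=C)c(OC)c1 | intermediate
8 | (2S,3R,4Z)-2-(4-hydroxy-3-methoxyphenyl)-4-[(4-hydroxy-3-methoxyphenyl)methylidene]-3-(hydroxymethyl)oxolan-3-ol | OC[C@@]1(O)[C@H](c2ccc(O)c(OC)c2)OC/C1=C/c1ccc(O)c(OC)c1 | intermediate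
9 | (4E)-4-{[(3R,4R,5S)-4-hydroxy-5-(4-hydroxy-3-methoxyphenyl)-4-(hydroxymethyl)oxolan-3-yl]methylidene}-2-methoxycyclohexa-2,5-dien-1-one (para-quinone methide, H on C5 cis to the C1 hydroxyl) | OC[C@@]1(O)[C@H](c2ccc(O)c(OC)c2)OC[C@H]1/C=C1\C=CC(=O)C(OC)=C1 | intermediate
10 | (1R,2S,5S,6R)-2,6-bis(4-hydroxy-3-methoxyphenyl)-3,7-dioxabicyclo[3.3.0]octan-1-ol (both aryl groups exo) | COc1cc([C@@H]2OC[C@@]3(O)[C@H](c4ccc(O)c(OC)c4)OC[C@@H]23)ccc1O | target

Total step count: 6. Longest linear sequence: 6 steps (from 1 and 2 to 10).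

Steps most likely to fail

Step 6. The excited styrene may only isomerise between E and Z without being protonated at C5. The quinone methide may be captured by the solvent. Protonation may also occur on the face of C5 that cannot cyclise, without return to 8. The fallback uses known chemistry, sets out from 7 and comes back at 10. Compound 7 is treated with PhSeCl and NaHCO3 in CH2Cl2 at −78 °C. Anti 5-endo selenoetherification places selenium on C5 on the face of the C1 hydroxyl and the C8 oxygen on benzylic C6. It should give the selenide (1R,2S,5R,6S)-2,6-bis[4-(allyloxy)-3-methoxyphenyl]-5-(phenylselanyl)-3,7-dioxabicyclo[3.3.0]octan-1-ol F1, with the aryl group on C6 exo as a consequence of the alkene geometry. Bu3SnH and AIBN in toluene at 80 °C should replace selenium by hydrogen on the only accessible face of the bridgehead radical. This gives (1R,2S,5S,6R)-2,6-bis[4-(allyloxy)-3-methoxyphenyl]-3,7-dioxabicyclo[3.3.0]octan-1-ol F2. Pd(PPh3)4 and morpholine in THF then remove both allyl groups to give 10.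

Step 4. The free 1,4-diol may chelate titanium and erode the facial selectivity of the epoxidation. The electron-rich benzylic epoxide may also open through a free cation, with loss of the inversion at C2. The fallback sets out from 5 and comes back at 7. Compound 5 is silylated with TBSCl and imidazole in DMF to the bis(tert-butyldimethylsilyl) ether of 5 F3. Shi epoxidation with the D-fructose-derived ketone and a limiting amount of KHSO5 (as 2KHSO5·KHSO4·K2SO4), buffered with K2CO3 in MeCN–dimethoxymethane–water at 0 °C, needs no directing hydroxyl. It should give the (2R,3R)-mono-epoxide of F3 F4. Bu4NF in THF then frees both hydroxyls, and the C4 alkoxide should close ring B at C2 by way of 6 to give 7. Ti(OiPr)4 in CH2Cl2 is added if the closure lags.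

Step 1. The second condensation may stall at the mono-arylidene carboxylate, and mixtures of alkene isomers may form. The fallback sets out from 1 and 2 and comes back at 3. One Stobbe condensation of 1 with one equivalent of 2 (KOtBu, tBuOH, reflux) gives the half-ester (3E)-4-[4-(allyloxy)-3-methoxyphenyl]-3-(ethoxycarbonyl)but-3-enoic acid F5. Fischer esterification (EtOH, catalytic H2SO4) gives diethyl (2E)-2-{[4-(allyloxy)-3-methoxyphenyl]methylidene}butanedioate F6. A second Stobbe condensation with 2 (NaOEt, EtOH, reflux) gives (2E,3E)-2,3-bis{[4-(allyloxy)-3-methoxyphenyl]methylidene}-4-ethoxy-4-oxobutanoic acid F7. Saponification (NaOH, aqueous EtOH; then HCl) gives 3.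

Further compounds
F1 | step 6 | (1R,2S,5R,6S)-2,6-bis[4-(allyloxy)-3-methoxyphenyl]-5-(phenylselanyl)-3,7-dioxabicyclo[3.3.0]octan-1-ol | C=CCOc1ccc(cc1OC)[C@@H]1OC[C@@]2(O)[C@H](c3ccc(OCC=C)c(OC)c3)OC[C@@]12[Se]c1ccccc1
F2 | step 6 | (1R,2S,5S,6R)-2,6-bis[4-(allyloxy)-3-methoxyphenyl]-3,7-dioxabicyclo[3.3.0]octan-1-ol | C=CCOc1ccc(cc1OC)[C@@H]1OC[C@@]2(O)[C@H](c3ccc(OCC=C)c(OC)c3)OC[C@@H]12
F3 | step 4 | bis(tert-butyldimethylsilyl) ether of 5 | C=CCOc1ccc(/C=C(/CO[Si](C)(C)C(C)(C)C)C(=C/c2ccc(OCC=C)c(OC)c2)\CO[Si](C)(C)C(C)(C)C)cc1OC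
F4 | step 4 | (2R,3R)-mono-epoxide of F3 | CC(C)(C)[Si](C)(C)OC[C@]1(O[C@@H]1c1ccc(OCC=C)c(OC)c1)/C(CO[Si](C)(C)C(C)(C)C)=C\c1ccc(OCC=C)c(OC)c1
F5 | step 1 | (3E)-4-[4-(allyloxy)-3-methoxyphenyl]-3-(ethoxycarbonyl)but-3-enoic acid | CCOC(=O)/C(=C/c1ccc(OCC=C)c(OC)c1)CC(=O)O
F6 | step 1 | diethyl (2E)-2-{[4-(allyloxy)-3-methoxyphenyl]methylidene}butanedioate | CCOC(=O)/C(=C/c1ccc(OCC=C)c(OC)c1)CC(=O)OCC
F7 | step 1 | (2E,3E)-2,3-bis{[4-(allyloxy)-3-methoxyphenyl]methylidene}-4-ethoxy-4-oxobutanoic acid | C=CCOc1ccc(/C=C(/C(=O)OCC)C(=C/c2ccc(OCC=C)c(OC)c2)\C(=O)O)cc1OC
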